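## Retrosynthetic overview

- Endgame: the target comes from acetylation of a C2 carbinol, itself made by conjugate hydride delivery to C3 of a C2=C3 dienone bis-angelate followed by Rubottom oxidation at C2. Hydride enters opposite the C4 oxygen and the ring oxirane, which gives the all-cis C3/C4/C5/C6 array.
- The dienone comes from an sp2–sp2 Suzuki union (C3–C7) of a bromo epoxy-enone with an alkenyl boronate that already carries C8 and the side-chain oxirane, then double angeloylation.
- The bromo epoxy-enone comes from a brominated quinone monoketal: CBS reduction sets C4, hydroxyl-directed epoxidation sets C5/C6, and the ketal is unmasked as the C1 ketone only afterwards.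
- Key step: the quinone monoketal is made in one flask from 2-bromo-5-methylphenol by double oxidative dearomatisation.
- Ring order: the carbocycle is the original benzene ring; the ring oxirane is closed in step 3 and the side-chain oxirane in step 7, before the union.

Assumption: 2-bromo-5-methylphenol, 2-bromoacrolein and angelic acid are purchased; in the Why lines positions follow the target skeleton (C1 ketone, C2 acetate, C3 side chain, C4 angelate, C5/C6 oxirane with methyl on C6, side chain C7 with its =CH2, C8 angelate, C9, C10/C11 oxirane).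

## Route

Step 1
Reactants: 1 2-bromo-5-methylphenol
Product: 3 2-bromo-4,4-dimethoxy-5-methylcyclohexa-2,5-dien-1-one, via 2-bromo-4-methoxy-5-methylphenol 2 (not isolated)
Conditions: PhI(OAc)2 (2.2 equiv), MeOH, 0 °C to rt
Reagents that add atoms: methanol, CO
Why: Hypervalent-iodine oxidative dearomatisation (Pelter type): the first equivalent methoxylates the free para position (giving 2 after tautomerisation) and the second converts 2 into the quinone monoketal, so one flask differentiates the ketone (future C4 carbinol), the ketal (future C1 ketone) and the two enone arms; no stereocentre.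

Step 2
Reactants: 3 2-bromo-4,4-dimethoxy-5-methylcyclohexa-2,5-dien-1-one
Product: 4 (1R)-2-bromo-4,4-dimethoxy-5-methylcyclohexa-2,5-dien-1-ol
Conditions: (S)-2-methyl-CBS-oxazaborolidine (20 mol%), catecholborane, toluene, −78 °C; buffered aqueous work-up, used crude
Reagents that add atoms: none
Why: Corey–Bakshi–Shibata reduction: the bromine-bearing alkenyl flank acts as the large group and the CH= flank as the small one, so hydride is delivered to one face and C4 is set (R here, S once bromine is replaced by carbon).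

Step 3
Reactants: 4 (1R)-2-bromo-4,4-dimethoxy-5-methylcyclohexa-2,5-dien-1-ol
Product: 5 (1S,2R,6S)-3-bromo-5,5-dimethoxy-6-methyl-7-oxabicyclo[4.1.0]hept-3-en-2-ol
Conditions: VO(acac)2 (5 mol%), t-BuOOH, toluene, 0 °C
Reagents that add atoms: tert-butyl hydroperoxide, CC(C)(C)OO
Why: Vanadium-catalysed hydroxyl-directed (Sharpless–Michaelson) epoxidation: the allylic alkoxide delivers oxygen to the electron-rich trisubstituted C5=C6 alkene on its own face (C5/C6 set cis to C4–OH), while the bromoalkene is too electron-poor to react.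

Step 4
Reactants: 5 (1S,2R,6S)-3-bromo-5,5-dimethoxy-6-methyl-7-oxabicyclo[4.1.0]hept-3-en-2-ol
Product: 6 (1S,5R,6S)-4-bromo-5-hydroxy-1-methyl-7-oxabicyclo[4.1.0]hept-3-en-2-one
Conditions: aq. HF (48%), MeCN, 0 °C
Reagents that add atoms: water, O
Why: Acid-catalysed ketal hydrolysis releases the C1 ketone only after C4 has been reduced, so the two carbonyl positions never have to be told apart; the oxirane next to the forming carbonyl is deactivated towards acid and no stereocentre is touched.

Step 5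
Reactants: 7 2-bromoacrolein
Product: 8 (3R)-2-bromohexa-1,5-dien-3-ol
Conditions: allylboronic acid pinacol ester, (R)-TRIP phosphoric acid (5 mol%), toluene, −30 °C; aqueous work-up
Reagents that add atoms: allylboronic acid pinacol ester, C=CCB1OC(C)(C)C(C)(C)O1
Why: Chiral-phosphoric-acid-catalysed allylboration (Antilla type) through a chair six-membered transition state; (R)-TRIP is assigned to give the (R)-carbinol (C8) by analogy with aryl aldehydes.

Step 6
Reactants: 8 (3R)-2-bromohexa-1,5-dien-3-ol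
Product: 9 (3R)-2-bromo-6-methylhepta-1,5-dien-3-ol
Conditions: second-generation Grubbs catalyst (5 mol%), 2-methyl-2-butene (excess), CH2Cl2, 40 °C
Reagents that add atoms: 2-methyl-2-butene, CC=C(C)C
Why: Olefin cross-metathesis: only the monosubstituted terminal alkene enters the cycle (the 1,1-disubstituted bromoalkene is inert) and is capped as the prenyl group; C8 is untouched.

Step 7
Reactants: 9 (3R)-2-bromo-6-methylhepta-1,5-dien-3-ol
Product: 10 (2R)-3-bromo-1-[(2S)-3,3-dimethyloxiran-2-yl]but-3-en-2-ol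
Conditions: L-fructose-derived Shi ketone (30 mol%), KHSO5 (as 2KHSO5·KHSO4·K2SO4), K2CO3, Bu4NHSO4 (cat.), MeCN/dimethoxymethane/aq. Na2B4O7 buffer, 0 °C
Reagents that add atoms: potassium peroxymonosulfate, [K+].[O-]S(=O)(=O)OO
Why: Shi asymmetric epoxidation: the chiral dioxirane attacks the trisubstituted alkene through the spiro transition state and the L-series ketone gives the (S)-oxirane (C10) under catalyst control; the bromoalkene does not react.

Step 8
Reactants: 10 (2R)-3-bromo-1-[(2S)-3,3-dimethyloxiran-2-yl]but-3-en-2-ol; 6 (1S,5R,6S)-4-bromo-5-hydroxy-1-methyl-7-oxabicyclo[4.1.0]hept-3-en-2-one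
Product: 12 (1S,5S,6S)-4-{(3R)-4-[(2S)-3,3-dimethyloxiran-2-yl]-3-hydroxybut-1-en-2-yl}-5-hydroxy-1-methyl-7-oxabicyclo[4.1.0]hept-3-en-2-one, via alkenyl pinacol boronate 11 (not isolated)
Conditions: 10, B2pin2, PdCl2(dppf) (5 mol%), KOAc, 1,4-dioxane, 80 °C; then 6, aq. K3PO4, 40 °C
Reagents that add atoms: none
Why: Miyaura borylation of the alkenyl bromide followed in the same flask by Suzuki–Miyaura coupling with the β-bromo enone (fast oxidative addition) forms the C3–C7 bond between two sp2 carbons, so no stereocentre is formed or touched.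

Step 9
Reactants: 12 the diol dienone from step 8; 13 angelic acid [(Z)-2-methylbut-2-enoic acid]
Product: 15 bis-angelate of 12 (C4–O and C8–O as (Z)-2-methylbut-2-enoates; stereocentres as in 12), via mixed anhydride 14 (not isolated)
Conditions: 13 (3 equiv), 2,4,6-trichlorobenzoyl chloride, Et3N, toluene, rt; then 12, 75 °C (no DMAP)
Reagents that add atoms: none
Why: Yamaguchi mixed-anhydride esterification acylates both secondary hydroxyls with retention; leaving out DMAP keeps the (Z)-angelate from isomerising to the tiglate.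

Step 10
Reactants: 15 bis-angelate dienone
Product: 18 (1S,3S,4S,5S,6S)-3-hydroxy-1-methyl-4-{(3R)-4-[(2S)-3,3-dimethyloxiran-2-yl]-3-[(Z)-2-methylbut-2-enoyloxy]but-1-en-2-yl}-2-oxo-7-oxabicyclo[4.1.0]heptan-5-yl (Z)-2-methylbut-2-enoate, via silyl enol ether 16 (not isolated), via 2-silyloxy ketone 17 (not isolated)
Conditions: [(Ph3P)CuH]6 (5 mol%), PhMe2SiH, toluene, 0 °C to rt; then dimethyldioxirane, acetone, −78 °C; then KF (cat.), THF–H2O, 0 °C
Reagents that add atoms: dimethyldioxirane, CC1(C)OO1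
Why: Copper-hydride conjugate hydrosilylation then Rubottom oxidation: hydride adds to C3 from the face opposite the C4 angelate and the oxirane, which places the side chain cis to both (C3), and the dioxirane then oxidises the silyl enol ether at C2 from the face opposite the new C3 side chain (C2–O trans to C3).

Step 11
Reactants: 18 the C2 hydroxy ketone
Product: 19 (1S,3S,4R,5S,6S)-3-acetoxy-1-methyl-4-{(3R)-4-[(2S)-3,3-dimethyloxiran-2-yl]-3-[(Z)-2-methylbut-2-enoyloxy]but-1-en-2-yl}-2-oxo-7-oxabicyclo[4.1.0]heptan-5-yl (Z)-2-methylbut-2-enoate (target)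
Conditions: Ac2O, pyridine, DMAP (5 mol%), CH2Cl2, 0 °C
Reagents that add atoms: acetic anhydride, CC(=O)OC(C)=O
Why: DMAP-catalysed O-acetylation of the only free hydroxyl, with retention at C2.

## Compound list

1 | 2-bromo-5-methylphenol | Cc1ccc(Br)c(O)c1 | starting material
2 | 2-bromo-4-methoxy-5-methylphenol | COc1cc(Br)c(O)cc1C | intermediate
3 | 2-bromo-4,4-dimethoxy-5-methylcyclohexa-2,5-dien-1-one | O=C1C=C(C)C(OC)(OC)C=C1Br | intermediate
4 | (1R)-2-bromo-4,4-dimethoxy-5-methylcyclohexa-2,5-dien-1-ol | O[C@@H]1C=C(C)C(OC)(OC)C=C1Br | intermediate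
5 | (1S,2R,6S)-3-bromo-5,5-dimethoxy-6-methyl-7-oxabicyclo[4.1.0]hept-3-en-2-ol (OH cis to oxirane) | O[C@@H]1[C@@H]2O[C@]2(C)C(OC)(OC)C=C1Br | intermediate
6 | (1S,5R,6S)-4-bromo-5-hydroxy-1-methyl-7-oxabicyclo[4.1.0]hept-3-en-2-one | O[C@@H]1[C@@H]2O[C@]2(C)C(=O)C=C1Br | intermediate
7 | 2-bromoacrolein (2-bromoprop-2-enal) | C=C(Br)C=O | starting material
8 | (3R)-2-bromohexa-1,5-dien-3-ol | C=C(Br)[C@@H](CC=C)O | intermediate
9 | (3R)-2-bromo-6-methylhepta-1,5-dien-3-ol | C=C(Br)[C@@H](CC=C(C)C)O | intermediate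
10 | (2R)-3-bromo-1-[(2S)-3,3-dimethyloxiran-2-yl]but-3-en-2-ol | C=C(Br)[C@@H](C[C@@H]1OC1(C)C)O | intermediate
11 | (2R)-1-[(2S)-3,3-dimethyloxiran-2-yl]-3-(4,4,5,5-tetramethyl-1,3,2-dioxaborolan-2-yl)but-3-en-2-ol | C=C(B1OC(C)(C)C(C)(C)O1)[C@@H](C[C@@H]1OC1(C)C)O | intermediate
12 | (1S,5S,6S)-4-{(3R)-4-[(2S)-3,3-dimethyloxiran-2-yl]-3-hydroxybut-1-en-2-yl}-5-hydroxy-1-methyl-7-oxabicyclo[4.1.0]hept-3-en-2-one | O[C@@H]1[C@@H]2O[C@]2(C)C(=O)C=C1C(=C)[C@@H](C[C@@H]3OC3(C)C)O | intermediate
13 | angelic acid, (Z)-2-methylbut-2-enoic acid | C/C=C(/C)C(=O)O | starting material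
14 | (Z)-2-methylbut-2-enoic 2,4,6-trichlorobenzoic anhydride | C/C=C(/C)C(=O)OC(=O)c1c(Cl)cc(Cl)cc1Cl | intermediate
15 | bis-angelate of 12 (C4–O and C8–O esterified, stereocentres as in 12) | C/C=C(/C)C(=O)O[C@@H]1[C@@H]2O[C@]2(C)C(=O)C=C1C(=C)[C@@H](C[C@@H]3OC3(C)C)OC(=O)/C(C)=C\C | intermediate
16 | C1 dimethylphenylsilyl enol ether (C1=C2) after hydride addition to C3 of 15; C3 side chain cis to the C4 angelate and the oxirane | C=C([C@@H]1[C@H](OC(=O)/C(C)=C\C)[C@@H]2O[C@]2(C)C(O[Si](C)(C)c2ccccc2)=C1)[C@@H](C[C@@H]1OC1(C)C)OC(=O)/C(C)=C\C | intermediate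
17 | C2 dimethylphenylsilyloxy ketone; C2–O trans to the C3 side chain, other centres as in 18 | C=C([C@@H]1[C@H](OC(=O)/C(C)=C\C)[C@@H]2O[C@]2(C)C(=O)[C@H]1O[Si](C)(C)c1ccccc1)[C@@H](C[C@@H]1OC1(C)C)OC(=O)/C(C)=C\C | intermediate
18 | (1S,3S,4S,5S,6S)-3-hydroxy-1-methyl-4-{(3R)-4-[(2S)-3,3-dimethyloxiran-2-yl]-3-[(Z)-2-methylbut-2-enoyloxy]but-1-en-2-yl}-2-oxo-7-oxabicyclo[4.1.0]heptan-5-yl (Z)-2-methylbut-2-enoate | C=C([C@@H]1[C@H](OC(=O)/C(C)=C\C)[C@@H]2O[C@]2(C)C(=O)[C@H]1O)[C@@H](C[C@@H]1OC1(C)C)OC(=O)/C(C)=C\C | intermediate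
19 | (1S,3S,4R,5S,6S)-3-acetoxy-1-methyl-4-{(3R)-4-[(2S)-3,3-dimethyloxiran-2-yl]-3-[(Z)-2-methylbut-2-enoyloxy]but-1-en-2-yl}-2-oxo-7-oxabicyclo[4.1.0]heptan-5-yl (Z)-2-methylbut-2-enoate, CNP0407453.2 | C=C([C@@H]1[C@H](OC(=O)/C(C)=C\C)[C@@H]2O[C@]2(C)C(=O)[C@H]1OC(C)=O)[C@@H](C[C@@H]1OC1(C)C)OC(=O)/C(C)=C\C | target

## Step count and risks

Total: 11 steps. Longest linear sequence: 8 steps (steps 1–4 and 8–11 from 2-bromo-5-methylphenol); the side-chain branch is 3 steps (5–7) before the union.

**Step 10 (most at risk).** Hydride may add 1,6 to the exocyclic methylene of the dienone instead of 1,4 to C3, or the face selectivity at C3 or C2 may be poor. The fallback sets out from 15 and replaces intermolecular conjugate hydride delivery by a 1,2-reduction and redox isomerisation. NaBH4 with CeCl3·7H2O in MeOH at −78 °C reduces the C1 ketone from the face opposite the oxirane to give the C1 allylic alcohol F1. H2-activated [Ir(cod)(PCy3)(py)]PF6 then moves the carbinol hydrogen suprafacially from C1 to C3, which can only touch the C2=C3 alkene, and gives the saturated C1 ketone F2 with the C3 hydrogen on the required face. LiN(SiMe3)2 followed by 2-(phenylsulfonyl)-3-phenyloxaziridine hydroxylates C2 opposite the side chain, and the route is rejoined at 18.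

**Step 2.** The oxazaborolidine may not distinguish the two alkenyl flanks of the cross-conjugated dienone well enough, and dienol 4 aromatises easily. The fallback sets out from 3 and gives up the asymmetric reduction. NaBH4 with CeCl3·7H2O gives the racemic dienol F3. Asymmetry is then introduced in the epoxidation as a kinetic resolution with VO(OiPr)3, a C2-symmetric chiral bishydroxamic acid ligand and t-BuOOH, run to about half conversion. Only the (R)-dienol is epoxidised and the unreacted (S)-dienol is discarded; the route is rejoined at 5.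

**Step 8.** The base-sensitive bromo epoxy-enone 6 or the epoxy alcohol 10 may not survive the one-flask borylation and coupling. The fallback sets out from 9 and 5: it couples earlier on a more robust bromide and epoxidises the side chain last. The prenyl bromo alcohol 9 is borylated (B2pin2, PdCl2(dppf), KOAc) to the alkenyl boronate F4. F4 is coupled with the ketal bromide 5 (aq. K3PO4) to give the diene diol ketal F5. Aqueous HF in MeCN unmasks the dienone diol F6, and the mixed-anhydride protocol with 13 gives the bis-angelate F7. Shi epoxidation with the L-fructose-derived ketone then oxidises the only electron-rich trisubstituted alkene, and the route is rejoined at 15.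

## Further compounds

F1 | step 10 | C1 allylic alcohol from 15 (C1–OH cis to the oxirane, C2=C3 retained) | C/C=C(/C)C(=O)O[C@@H]1[C@@H]2O[C@]2(C)[C@H](O)C=C1C(=C)[C@@H](C[C@@H]3OC3(C)C)OC(=O)/C(C)=C\C
F2 | step 10 | saturated C1 ketone (C2 methylene, C3 side chain cis to the C4 angelate and the oxirane) | C=C([C@@H]1[C@H](OC(=O)/C(C)=C\C)[C@@H]2O[C@]2(C)C(=O)C1)[C@@H](C[C@@H]1OC1(C)C)OC(=O)/C(C)=C\C
F3 | step 2 | racemic 2-bromo-4,4-dimethoxy-5-methylcyclohexa-2,5-dien-1-ol | OC1C=C(C)C(OC)(OC)C=C1Br
F4 | step 8 | (3R)-6-methyl-2-(4,4,5,5-tetramethyl-1,3,2-dioxaborolan-2-yl)hepta-1,5-dien-3-ol | C=C(B1OC(C)(C)C(C)(C)O1)[C@@H](CC=C(C)C)O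
F5 | step 8 | (1S,2S,6S)-3-[(3R)-3-hydroxy-6-methylhepta-1,5-dien-2-yl]-5,5-dimethoxy-6-methyl-7-oxabicyclo[4.1.0]hept-3-en-2-ol | O[C@@H]1[C@@H]2O[C@]2(C)C(OC)(OC)C=C1C(=C)[C@@H](CC=C(C)C)O
F6 | step 8 | (1S,5S,6S)-5-hydroxy-4-[(3R)-3-hydroxy-6-methylhepta-1,5-dien-2-yl]-1-methyl-7-oxabicyclo[4.1.0]hept-3-en-2-one | O[C@@H]1[C@@H]2O[C@]2(C)C(=O)C=C1C(=C)[C@@H](CC=C(C)C)O
F7 | step 8 | bis-angelate of F6 (both hydroxyls as (Z)-2-methylbut-2-enoates) | C/C=C(/C)C(=O)O[C@@H]1[C@@H]2O[C@]2(C)C(=O)C=C1C(=C)[C@@H](CC=C(C)C)OC(=O)/C(C)=C\C
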